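**Target:** (2S,3S,5S)-5-bromo-2-[(1R,3S,4S)-4-bromo-3-chloro-4-methylcyclohexyl]-2,6,6-trimethyloxan-3-ol (CID46881070). In the chair forms, the carbocycle carries the oxanyl group equatorial with Cl and Br trans-diaxial and CH3 equatorial. The oxane carries Br equatorial, OH axial, 2-CH3 axial and the cyclohexyl group equatorial.

**Assumptions:** 4-Bromoanisole is converted to its Grignard reagent in situ and this is counted inside step 2. The step 6 catalyst is defined operationally as the enantiomer that gives the (2S,4R) chloroketone 9 from 8.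

## Retrosynthetic overview

1. C–Br (tertiary) ⇐ tertiary carbinol by SN1; C–CH3 ⇐ ketone + MeM; C–Cl ⇐ catalytic desymmetrising α-chlorination of a Cs-symmetric 4-substituted cyclohexanone, which sets both ring CH stereocentres at once.
2. The 4-substituted cyclohexanone ⇐ a p-anisyl ring by Birch dearomatisation, enol-ether hydrolysis and alkene hydrogenation; the arene is a masked, stereochemically silent 4-oxocyclohexyl group.
3. Oxane ⇐ 6-endo bromoetherification of a prenyl group by the tertiary alcohol.
4. syn-Diol ⇐ chelation-controlled addition of p-anisylMgBr to (S)-3-hydroxy-6-methylhept-5-en-2-one ⇐ D-proline α-aminoxylation of 6-methylhept-5-en-2-one.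
5. Ring order: the carbocycle is present from the start as the arene (unmasked in step 3), the oxane is closed in step 4, and the carbocycle is functionalised last (steps 6–8).

## Route

**Step 1**
Reactants: 1, 6-methylhept-5-en-2-one; 2, nitrosobenzene
Product: 3, (3S)-3-hydroxy-6-methylhept-5-en-2-one
Conditions: D-proline (20 mol%), DMSO, rt, 1 in excess (5 equiv), slow addition of 2; then CuSO4·5H2O (30 mol%), MeOH, 0 °C
Reagents that add atoms: nitrosobenzene, O=Nc1ccccc1 (only its O is retained)
Why: Proline-enamine O-selective nitroso aldol (α-aminoxylation) at the more substituted CH2 enamine, with D-proline's acid delivering PhN=O to the face that gives 3S (L-proline gives R); Cu(II) then cleaves the N–O bond.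

**Step 2**
Reactants: 3; 4, 4-bromoanisole (as its Grignard reagent)
Product: 5, (2S,3S)-2-(4-methoxyphenyl)-6-methylhept-5-ene-2,3-diol
Conditions: 4 (2.6 equiv), Mg, THF, rt; then 3, THF/Et2O, −78 → 0 °C; pH 7 buffer work-up
Reagents that add atoms: 4-methoxyphenylmagnesium bromide (from 4), COc1ccc([Mg]Br)cc1
Why: Cram-chelate Grignard addition: the magnesium alkoxide of the α-OH chelates the ketone and the aryl group attacks from the face of the α-H, setting the tertiary carbinol as 2S (syn-diol, 2S,3S).

**Step 3 (key dearomatisation)**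
Reactants: 5
Product: 6, 4-[(2S,3S)-2,3-dihydroxy-6-methylhept-5-en-2-yl]cyclohex-3-en-1-one
Conditions: Li (12 equiv), NH3(l)/THF, t-BuOH, −78 → −33 °C; NH4Cl; then (CO2H)2, THF/H2O, 0 °C
Reagents that add atoms: water, O (carbonyl oxygen after enol-ether hydrolysis); the Birch step adds only H
Why: Birch reduction gives the 1-methoxy-4-alkylcyclohexa-1,4-diene, and mild oxalic acid hydrolysis gives the unconjugated β,γ-enone; the benzylic C–O bond survives as its lithium alkoxide, the isolated prenyl alkene is inert, and no stereocentre is created.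

**Step 4**
Reactants: 6
Product: 7, 4-[(2S,3S,5S)-5-bromo-3-hydroxy-2,6,6-trimethyloxan-2-yl]cyclohex-3-en-1-one
Conditions: TBCO (1.1 equiv), CH2Cl2, −20 → 0 °C
Reagents that add atoms: 2,4,4,6-tetrabromocyclohexa-2,5-dienone (TBCO), O=C1C(Br)=CC(Br)(Br)C=C1Br
Why: Bromonium-induced 6-endo (Markovnikov) bromoetherification by the tertiary OH on the most nucleophilic alkene; anti addition through a chair with Br equatorial, the 2-CH3 (not the ring substituent) axial next to the new gem-dimethyl group, and OH axial sets 5S.

**Step 5**
Reactants: 7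
Product: 8, 4-[(2S,3S,5S)-5-bromo-3-hydroxy-2,6,6-trimethyloxan-2-yl]cyclohexan-1-one
Conditions: H2 (1 atm), [Ir(cod)(PCy3)(py)]PF6 (5 mol%), CH2Cl2, rt
Reagents that add atoms: none
Why: Hydroxyl-directed homogeneous (Crabtree) hydrogenation of the hindered trisubstituted alkene, which leaves the ketone and the alkyl bromide untouched; the resulting ring is Cs-symmetric, so no stereochemical issue arises.

**Step 6 (symmetry-breaking step)**
Reactants: 8
Product: 9, (2S,4R)-4-[(2S,3S,5S)-5-bromo-3-hydroxy-2,6,6-trimethyloxan-2-yl]-2-chlorocyclohexan-1-one (Cl axial, trans to the equatorial oxanyl group)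
Conditions: NCS (1.5 equiv), the appropriate enantiomer of trans-4,5-diphenylimidazolidine (20 mol%), 2-nitrobenzoic acid (50 mol%), MeCN, −24 °C
Reagents that add atoms: N-chlorosuccinimide, O=C1CCC(=O)N1Cl
Why: Enamine-catalysed enantioselective α-chlorination used as a desymmetrisation: the C2-symmetric amine fixes the configuration at the C–Cl carbon as S, and axial C–Cl formation on the conformationally locked ring is possible on the open face for only one of the two enantiotopic arms, so C2 (S) and C4 (R) are set together.

**Step 7**
Reactants: 9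
Product: 10, (1R,2S,4R)-4-[(2S,3S,5S)-5-bromo-3-hydroxy-2,6,6-trimethyloxan-2-yl]-2-chloro-1-methylcyclohexan-1-ol (CH3 axial, OH equatorial and cis to Cl)
Conditions: MeMgBr (3 equiv), CeCl3 (3 equiv), THF, −78 °C; AcOH quench at −78 °C
Reagents that add atoms: methylmagnesium bromide, C[Mg]Br
Why: Organocerium 1,2-addition (non-basic, so no enolisation or epoxide closure) anti to the axial C–Cl bond (Cornforth/Felkin) gives mainly the 1R carbinol; this centre is re-formed in step 8, so its configuration does not matter.

**Step 8**
Reactants: 10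
Product: 11, the target
Conditions: TMSBr (3 equiv), CH2Cl2, −20 → 0 °C; aqueous citric acid/THF work-up (removes the transient secondary O-TMS)
Reagents that add atoms: bromotrimethylsilane, C[Si](C)(C)Br
Why: SN1 substitution of the tertiary alcohol: the tertiary cation is captured by bromide anti to the axial C–Cl bond (chloronium-like assistance, trans-diaxial opening), giving the Me-equatorial 4S bromide from either carbinol epimer, while the secondary OH is only silylated.

## Compound list

1 | 6-methylhept-5-en-2-one | CC(=O)CCC=C(C)C | starting material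
2 | nitrosobenzene | O=Nc1ccccc1 | starting material
3 | (3S)-3-hydroxy-6-methylhept-5-en-2-one | CC(=O)[C@@H](O)CC=C(C)C | intermediate
4 | 4-bromoanisole | COc1ccc(Br)cc1 | starting material
5 | (2S,3S)-2-(4-methoxyphenyl)-6-methylhept-5-ene-2,3-diol | O[C@@](C)(c1ccc(OC)cc1)[C@@H](O)CC=C(C)C | intermediate
6 | 4-[(2S,3S)-2,3-dihydroxy-6-methylhept-5-en-2-yl]cyclohex-3-en-1-one | O[C@@](C)(C1=CCC(=O)CC1)[C@@H](O)CC=C(C)C | intermediate
7 | 4-[(2S,3S,5S)-5-bromo-3-hydroxy-2,6,6-trimethyloxan-2-yl]cyclohex-3-en-1-one | CC1(C)O[C@@](C)(C2=CCC(=O)CC2)[C@@H](O)C[C@@H]1Br | intermediate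
8 | 4-[(2S,3S,5S)-5-bromo-3-hydroxy-2,6,6-trimethyloxan-2-yl]cyclohexan-1-one | CC1(C)O[C@@](C)(C2CCC(=O)CC2)[C@@H](O)C[C@@H]1Br | intermediate
9 | (2S,4R)-4-[(2S,3S,5S)-5-bromo-3-hydroxy-2,6,6-trimethyloxan-2-yl]-2-chlorocyclohexan-1-one | CC1(C)O[C@@](C)([C@@H]2CCC(=O)[C@@H](Cl)C2)[C@@H](O)C[C@@H]1Br | intermediate
10 | (1R,2S,4R)-4-[(2S,3S,5S)-5-bromo-3-hydroxy-2,6,6-trimethyloxan-2-yl]-2-chloro-1-methylcyclohexan-1-ol | CC1(C)O[C@@](C)([C@@H]2CC[C@@](C)(O)[C@@H](Cl)C2)[C@@H](O)C[C@@H]1Br | intermediate
11 | (2S,3S,5S)-5-bromo-2-[(1R,3S,4S)-4-bromo-3-chloro-4-methylcyclohexyl]-2,6,6-trimethyloxan-3-ol | CC1(C)O[C@@](C)([C@@H]2CC[C@](C)(Br)[C@@H](Cl)C2)[C@@H](O)C[C@@H]1Br | target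

## Step count and risks

Total steps: 8. Longest linear sequence: 8 (1 → 3 → 5 → 6 → 7 → 8 → 9 → 10 → 11).

Steps most likely to fail:

1. **Step 6 (desymmetrising chlorination).** The catalyst may not discriminate the two arms well on this bulky, hydroxylated substrate, giving the cis (2S,4S) isomer as well. Fallback: break the symmetry at the enolisation stage instead, using a chiral lithium amide (bis(1-phenylethyl)amide/LiCl, in situ TMSCl, which also silylates the OH) to form a single silyl enol ether, then chlorinate it axially with NCS.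
2. **Step 4 (bromoetherification).** 5-exo oxolane formation and the C5 epimer can compete, and the β,γ-enone may be α-brominated. Fallback: build the oxane by reagent-controlled epoxide chemistry: Shi epoxidation of the prenyl alkene, acid-catalysed 6-endo opening by the tertiary OH to the 5-hydroxy oxane, then displacement of that secondary alcohol by bromide with inversion (chloromesylate, Bu4NBr).
3. **Step 8 (tertiary bromide).** Elimination, opening of the di-tertiary ether, or the C4 epimer are possible. Fallback: reach the same cation from carbon rather than oxygen: methylenate ketone 9 (Cp2TiMe2) and add HBr in the Markovnikov sense to the exocyclic alkene.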